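**Retrosynthetic overview**

1. The plan rests on ring B being a mono-acylated resorcinol: the oxygen on C4' carries the ring A aroyl group, the oxygen on C2' is a separate (methyl ether) oxygen, C1' bears the carboxyl and C6' the pentyl chain.
2. Target 22 ⇐ dibenzyl compound 21 (both benzyl groups removed) ⇐ phenol 20 (O-methylation at C2').
3. Ring B of 20 ⇐ propargylic ester 17 + CO 18: C2' is the CO carbon (bonds C1'–C2' and C2'–C3'), and the aroyloxy group goes back from C4' to the carbinol carbon (future C5').
4. 17 ⇐ enynol 9 (from keto acetal 4 by olefination, hydrolysis and ethynyl addition) + ring A acid chloride 16 (from olivetol 10 by formylation, O-methylation, O-benzylation and oxidation).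
5. Ring order: ring A is bought as olivetol; ring B is the only ring made, in step 11.

Key step: step 11

Assumption: ring B is numbered as in the depside name (C1' carboxyl carbon, C2' methoxy carbon, C4' carbon bearing the ester oxygen, C6' pentyl carbon). The target has no stereocentre, so the one carbinol centre on the way is carried as the racemate.

**Route**

Step 1
Reactants: 1 methyl dimethoxyacetate; 2 pentylmagnesium bromide
Product: 4 1,1-dimethoxyheptan-2-one, via bromomagnesium hemiketal alkoxide 3 (not isolated)
Conditions: 2 (1.05 equiv), THF/Et2O, −78 °C; quench at −78 °C, aq. NH4Cl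
Reagents that add atoms: none
Why: Grignard acyl substitution, in which tetrahedral adduct 3 should persist at −78 °C as a magnesium chelate of the α-methoxy oxygens, so that the ketone is released only on quench and a second addition is avoided.

Step 2
Reactants: 4 1,1-dimethoxyheptan-2-one; 5 benzyl diethylphosphonoacetate
Product: 6 benzyl (E)-3-(dimethoxymethyl)oct-2-enoate
Conditions: NaH, THF, 0 °C to rt; chromatography to remove the Z isomer
Reagents that add atoms: none
Why: Horner–Wadsworth–Emmons olefination of an activated α-keto acetal, which should place the ester trans to the branched dimethoxymethyl group (E) in preference to the unbranched pentyl chain.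

Step 3
Reactants: 6 benzyl (E)-3-(dimethoxymethyl)oct-2-enoate
Product: 7 benzyl (E)-3-formyloct-2-enoate
Conditions: 2 M aq. HCl, THF, rt
Reagents that add atoms: water, O
Why: Acid-catalysed acetal hydrolysis, which the benzyl ester tolerates and which should keep the E geometry, the more stable arrangement with formyl and ester trans.

Step 4
Reactants: 7 benzyl (E)-3-formyloct-2-enoate; 8 ethynylmagnesium bromide
Product: 9 benzyl (E)-4-hydroxy-3-pentylhex-2-en-5-ynoate (racemic)
Conditions: 8 (1.1 equiv), THF, −78 °C; aq. NH4Cl
Reagents that add atoms: none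
Why: 1,2-Addition of an alkynyl Grignard reagent to the aldehyde, which at −78 °C is far more electrophilic than the benzyl enoate; the new carbinol centre forms as a racemate and needs no control because it becomes aromatic in step 11.

Step 5
Reactants: 10 olivetol (5-pentylresorcinol)
Product: 12 2,4-dihydroxy-6-pentylbenzaldehyde, via aryl dimethyliminium chloride 11 (not isolated)
Conditions: POCl3, DMF, 0 °C to rt; then H2O, NaOAc, 50 °C
Reagents that add atoms: N,N-dimethylformamide, CN(C)C=O; water, O
Why: Vilsmeier–Haack formylation, which should attack the carbon ortho to one hydroxyl and para to the other and not the crowded carbon between the two hydroxyls; hydrolysis of iminium salt 11 gives the aldehyde.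

Step 6
Reactants: 12 2,4-dihydroxy-6-pentylbenzaldehyde
Product: 13 2-hydroxy-4-methoxy-6-pentylbenzaldehyde
Conditions: MeI (1.05 equiv), K2CO3, acetone, rt to 40 °C
Reagents that add atoms: iodomethane, CI
Why: Williamson etherification in which the 2-hydroxyl is held in a hydrogen bond to the aldehyde, so that one equivalent of MeI should alkylate the freer and more acidic 4-hydroxyl.

Step 7
Reactants: 13 2-hydroxy-4-methoxy-6-pentylbenzaldehyde
Product: 14 2-benzyloxy-4-methoxy-6-pentylbenzaldehyde
Conditions: BnBr, K2CO3, DMF, 60 °C
Reagents that add atoms: benzyl bromide, BrCc1ccccc1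
Why: Williamson benzylation of the one remaining, chelated phenol under more forcing conditions, installing a group that hydrogenolysis removes at the end.

Step 8
Reactants: 14 2-benzyloxy-4-methoxy-6-pentylbenzaldehyde
Product: 15 2-benzyloxy-4-methoxy-6-pentylbenzoic acid
Conditions: NaClO2, NaH2PO4, 2-methyl-2-butene, t-BuOH/H2O, rt
Reagents that add atoms: sodium chlorite, [Na+].[O-]Cl=O
Why: Pinnick oxidation of the aldehyde, with the alkene scavenger removing hypochlorous acid so that the electron-rich ring is not chlorinated and the benzyl ether is untouched.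

Step 9
Reactants: 15 2-benzyloxy-4-methoxy-6-pentylbenzoic acid
Product: 16 2-benzyloxy-4-methoxy-6-pentylbenzoyl chloride
Conditions: (COCl)2, cat. DMF, CH2Cl2, 0 °C to rt; evaporate, use crude
Reagents that add atoms: oxalyl chloride, O=C(Cl)C(=O)Cl
Why: Acid chloride formation through the chloroiminium catalyst, chosen because the acid carries two ortho substituents and needs a strongly activated acyl donor.

Step 10
Reactants: 9 benzyl (E)-4-hydroxy-3-pentylhex-2-en-5-ynoate; 16 2-benzyloxy-4-methoxy-6-pentylbenzoyl chloride
Product: 17 benzyl (E)-4-[(2-benzyloxy-4-methoxy-6-pentylbenzoyl)oxy]-3-pentylhex-2-en-5-ynoate (racemic)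
Conditions: Et3N, DMAP, CH2Cl2, 0 °C to rt
Reagents that add atoms: none
Why: DMAP-catalysed acylation of the secondary alcohol by the acyl chloride, under a mild amine base at low temperature that should leave the acidic propargylic hydrogen and the E alkene unchanged.

Step 11
Reactants: 17 benzyl (E)-4-[(2-benzyloxy-4-methoxy-6-pentylbenzoyl)oxy]-3-pentylhex-2-en-5-ynoate; 18 carbon monoxide
Product: 20 benzyl 4-[(2-benzyloxy-4-methoxy-6-pentylbenzoyl)oxy]-2-hydroxy-6-pentylbenzoate, via cyclohexa-2,4-dienone tautomer 19 (not isolated)
Conditions: [RhCl(CO)2]2 (5 mol %, monovalent rhodium), CO (about 50 atm), CH2Cl2, 80 °C, autoclave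
Reagents that add atoms: none
Why: Monovalent rhodium should bind the terminal alkyne so that the aroyl carbonyl oxygen attacks the internal alkyne carbon and a 1,2-acyloxy shift forms O–C4' and leaves a rhodium vinylcarbene at C3' in conjugation with C4'=C5' and the enoate C6'=C1'. CO is then taken up at the carbene carbon (bond C2'–C3') and six-membered ring B closes by bond C1'–C2', either through 6π-electrocyclisation of the dienylketene or through CO insertion and reductive elimination from a rhodacyclohexadiene, giving dienone 19. Dienone 19 should enolise at once through the hydrogen on C1', which lies between ketone and ester, to give phenol 20. The closest known reaction type is the [RhCl(CO)2]2-catalysed carbonylative [5+1] benzannulation of 3-acyloxy-1,4-enynes to resorcinol monoesters. No stereocentre is formed, since the racemic carbinol carbon becomes aromatic C5' and the transient centre at C1' of 19 is lost on enolisation. The step needs 1,2- and not 1,3-acyloxy migration, which the unsubstituted alkyne terminus favours, and the E geometry keeps the ester on C1' turned away from the closing termini; the electron-poor enoate, less rich than the alkenes of the known cases, is the main uncertainty.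

Step 12
Reactants: 20 benzyl 4-[(2-benzyloxy-4-methoxy-6-pentylbenzoyl)oxy]-2-hydroxy-6-pentylbenzoate
Product: 21 benzyl 4-[(2-benzyloxy-4-methoxy-6-pentylbenzoyl)oxy]-2-methoxy-6-pentylbenzoate
Conditions: MeI, K2CO3, dry DMF, rt
Reagents that add atoms: iodomethane, CI
Why: Williamson methylation of the only free hydroxyl (C2'), under a mild carbonate base in dry solvent that the hindered, di-ortho-substituted aryl ester link should withstand.

Step 13
Reactants: 21 benzyl 4-[(2-benzyloxy-4-methoxy-6-pentylbenzoyl)oxy]-2-methoxy-6-pentylbenzoate
Product: 22 2'-O-methylperlatolic acid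
Conditions: H2 (1 atm), Pd/C (10 wt % Pd on carbon, zerovalent palladium), EtOAc, rt
Reagents that add atoms: none
Why: Hydrogenolysis cleaves the benzyl ether on ring A and the benzyl ester on ring B in one operation, while the aryl ester link and the methyl ethers are inert to these conditions.

**Compound list**

1 | methyl dimethoxyacetate | COC(OC)C(=O)OC | starting material
2 | pentylmagnesium bromide | CCCCC[Mg]Br | starting material
3 | bromomagnesium 1,1,2-trimethoxyheptan-2-olate (hemiketal alkoxide, not isolated) | CCCCCC(OC)(O[Mg]Br)C(OC)OC | intermediate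
4 | 1,1-dimethoxyheptan-2-one | CCCCCC(=O)C(OC)OC | intermediate
5 | benzyl diethylphosphonoacetate | CCOP(=O)(CC(=O)OCc1ccccc1)OCC | starting material
6 | benzyl (E)-3-(dimethoxymethyl)oct-2-enoate | COC(OC)/C(CCCCC)=C/C(=O)OCc1ccccc1 | intermediate
7 | benzyl (E)-3-formyloct-2-enoate | O=C/C(CCCCC)=C/C(=O)OCc1ccccc1 | intermediate
8 | ethynylmagnesium bromide | C#C[Mg]Br | starting material
9 | benzyl (E)-4-hydroxy-3-pentylhex-2-en-5-ynoate (racemic) | C#CC(O)/C(CCCCC)=C/C(=O)OCc1ccccc1 | intermediate
10 | olivetol (5-pentylbenzene-1,3-diol) | CCCCCc1cc(O)cc(O)c1 | starting material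
11 | [(2,4-dihydroxy-6-pentylphenyl)methylidene]dimethylammonium chloride (not isolated) | CCCCCc1cc(O)cc(O)c1C=[N+](C)C.[Cl-] | intermediate
12 | 2,4-dihydroxy-6-pentylbenzaldehyde | CCCCCc1cc(O)cc(O)c1C=O | intermediate
13 | 2-hydroxy-4-methoxy-6-pentylbenzaldehyde | CCCCCc1cc(OC)cc(O)c1C=O | intermediate
14 | 2-benzyloxy-4-methoxy-6-pentylbenzaldehyde | CCCCCc1cc(OC)cc(OCc2ccccc2)c1C=O | intermediate
15 | 2-benzyloxy-4-methoxy-6-pentylbenzoic acid | CCCCCc1cc(OC)cc(OCc2ccccc2)c1C(=O)O | intermediate
16 | 2-benzyloxy-4-methoxy-6-pentylbenzoyl chloride | CCCCCc1cc(OC)cc(OCc2ccccc2)c1C(=O)Cl | intermediate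
17 | benzyl (E)-4-[(2-benzyloxy-4-methoxy-6-pentylbenzoyl)oxy]-3-pentylhex-2-en-5-ynoate (racemic) | C#CC(OC(=O)c1c(CCCCC)cc(OC)cc1OCc1ccccc1)/C(CCCCC)=C/C(=O)OCc1ccccc1 | intermediate
18 | carbon monoxide | [C-]#[O+] | starting material
19 | benzyl 4-[(2-benzyloxy-4-methoxy-6-pentylbenzoyl)oxy]-2-oxo-6-pentylcyclohexa-3,5-diene-1-carboxylate (racemic, not isolated) | CCCCCC1=CC(OC(=O)c2c(CCCCC)cc(OC)cc2OCc2ccccc2)=CC(=O)C1C(=O)OCc1ccccc1 | intermediate
20 | benzyl 4-[(2-benzyloxy-4-methoxy-6-pentylbenzoyl)oxy]-2-hydroxy-6-pentylbenzoate | CCCCCc1cc(OC)cc(OCc2ccccc2)c1C(=O)Oc1cc(CCCCC)c(C(=O)OCc2ccccc2)c(O)c1 | intermediate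
21 | benzyl 4-[(2-benzyloxy-4-methoxy-6-pentylbenzoyl)oxy]-2-methoxy-6-pentylbenzoate | CCCCCc1cc(OC)cc(OCc2ccccc2)c1C(=O)Oc1cc(CCCCC)c(C(=O)OCc2ccccc2)c(OC)c1 | intermediate
22 | 2'-O-methylperlatolic acid | CCCCCc1cc(OC)cc(O)c1C(=O)Oc1cc(CCCCC)c(C(=O)O)c(OC)c1 | target

**Step count and risks**

Total step count: 13. Longest linear sequence: 9 steps (steps 5 to 13, from olivetol 10).

Steps most likely to fail:

Step 11. The 1,2-acyloxy shift may be slow on an enyne whose alkene is an electron-poor enoate. A 1,3-shift to an allenyl ester, alkyne oligomerisation, or cyclisation of the vinylcarbene without CO uptake could then take over. The fallback gives up the benzannulation and builds the depside by classical esterification. It sets out from aldehyde 12 and acid chloride 16 and comes back to the route at target 22. Acylation of the free 4-hydroxyl of 12 with 16 (pyridine, DMAP, CH2Cl2; the 2-hydroxyl is hydrogen-bonded to the aldehyde) should give 4-formyl-3-hydroxy-5-pentylphenyl 2-benzyloxy-4-methoxy-6-pentylbenzoate F1. Methylation (MeI, K2CO3, DMF) should give 4-formyl-3-methoxy-5-pentylphenyl 2-benzyloxy-4-methoxy-6-pentylbenzoate F2. Pinnick oxidation (NaClO2, NaH2PO4, 2-methyl-2-butene) should give 4-[(2-benzyloxy-4-methoxy-6-pentylbenzoyl)oxy]-2-methoxy-6-pentylbenzoic acid F3, and hydrogenolysis over Pd/C should then give 22.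

Step 10. Acylation by the di-ortho-substituted acid chloride may be slow. That would leave time for the amine base to shift the doubly activated propargylic hydrogen, isomerising the enyne to an allene or a conjugated dienoate. The fallback activates the alcohol and not the acid. It sets out from acid 15 and alcohol 9 and comes back at ester 17 by a Mitsunobu esterification (PPh3, diisopropyl azodicarboxylate, toluene, 0 °C). There the hindered carboxylate acts only as nucleophile, and the inversion at the racemic carbinol has no consequence. This fallback makes no new compound (F0).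

Step 1. The tetrahedral adduct may collapse before the quench, and the released ketone would then take up a second equivalent of Grignard reagent to give the tertiary alcohol. The fallback moves the acyl transfer to a stable chelate. It sets out from ester 1 and comes back at ketone 4. Aminolysis of 1 (MeNHOMe·HCl, i-PrMgCl, THF, −20 °C) should give N-methoxy-N-methyl-2,2-dimethoxyacetamide F4, and treatment with pentylmagnesium bromide 2 (THF, 0 °C) should then give 4 after aqueous work-up.

**Further compounds**

F1 | step 11 | 4-formyl-3-hydroxy-5-pentylphenyl 2-benzyloxy-4-methoxy-6-pentylbenzoate | CCCCCc1cc(OC)cc(OCc2ccccc2)c1C(=O)Oc1cc(CCCCC)c(C=O)c(O)c1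
F2 | step 11 | 4-formyl-3-methoxy-5-pentylphenyl 2-benzyloxy-4-methoxy-6-pentylbenzoate | CCCCCc1cc(OC)cc(OCc2ccccc2)c1C(=O)Oc1cc(CCCCC)c(C=O)c(OC)c1
F3 | step 11 | 4-[(2-benzyloxy-4-methoxy-6-pentylbenzoyl)oxy]-2-methoxy-6-pentylbenzoic acid | CCCCCc1cc(OC)cc(OCc2ccccc2)c1C(=O)Oc1cc(CCCCC)c(C(=O)O)c(OC)c1
F0 | step 10 | none | none
F4 | step 1 | N-methoxy-N-methyl-2,2-dimethoxyacetamide | COC(OC)C(=O)N(C)OC
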